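**Retrosynthetic overview**

1. The strategy rests on ring A of the benzofuran (C3a, C4, C5, C6, C7, C7a): oxygen on C4 and C6, the quaternary 2-methylbut-3-en-2-yl carbon on C7 and the furan oxygen O1 on C7a. This is the pattern that a ketene/ynol ether benzannulation onto a 2-furyl group produces.
2. Last disconnection: the silyl ethers on C6–O and C5′–O (ring B: prenyl on C2′, OMe on C3′, OH on C5′) lead back to bis-silyl ether 30.
3. Key disconnection of 30: C4–C5 and C6–C7 (ketene + ynol ether [2+2]) and C3a–C4 (6π closure) lead back to furyl α-diazo ketone 17 and (triisopropylsilyloxy)ethyne 25; the C7–C7a bond is made by furyl migration in the Wolff step.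
4. 17 comes from ketone 14 by diazo transfer; 14 from 2-arylfuran 8 by C5 lithiation and Weinreb acylation; 8 from Suzuki coupling of furan-2-boronic acid with bromide 6; 6 from ortho-lithiation/prenylation of silylated 3-bromo-5-methoxyphenol; 25 from THF through a 2-bromovinyl silyl ether.
5. Ring order: ring B and the furan are bought; ring A is the only ring built, last, on the furan.

Key step: step 10

Remark: the target has no stereocentre; benzofuran numbering (O1, C2, C3, C3a, C4–C7, C7a) is used, and Ar = 3-methoxy-2-(3-methylbut-2-en-1-yl)-5-(triisopropylsilyloxy)phenyl. Triisopropylsilyl is used on both the ring-B phenol and the ynol ether so that one fluoride treatment releases the target.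

**Route**

Step 1
Reactants: 1 3-bromo-5-methoxyphenol
Product: 2 (3-bromo-5-methoxyphenoxy)triisopropylsilane
Conditions: TIPSCl, imidazole, DMF, rt
Reagents that add atoms: chlorotriisopropylsilane, CC(C)[Si](Cl)(C(C)C)C(C)C
Why: Phenol O-silylation with a silyl chloride and imidazole is routine, and the bulky triisopropylsilyl ether is chosen to survive the organolithium, aqueous-base coupling and diazo-transfer steps and to shield the ring positions next to it.

Step 2
Reactants: 2 (3-bromo-5-methoxyphenoxy)triisopropylsilane; 3 prenyl bromide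
Product: 6 [3-bromo-5-methoxy-4-(3-methylbut-2-en-1-yl)phenoxy]triisopropylsilane, via aryllithium 4 (not isolated), via arylcopper 5 (not isolated)
Conditions: LDA, THF, −78 °C; CuBr·SMe2, −78 °C; 3, −78 → 0 °C
Reagents that add atoms: none
Why: Directed ortho-metalation by the amide base should remove the most acidic ring hydrogen, the one flanked by Br and OMe (the silyloxy side is shielded), and the aryllithium, kept cold to avoid loss of LiBr to an aryne and converted into the arylcopper, should be allylated by prenyl bromide at its primary carbon (copper-mediated SN2-type allylation).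

Step 3
Reactants: 6 [3-bromo-5-methoxy-4-(3-methylbut-2-en-1-yl)phenoxy]triisopropylsilane; 7 furan-2-boronic acid
Product: 8 [3-(furan-2-yl)-5-methoxy-4-(3-methylbut-2-en-1-yl)phenoxy]triisopropylsilane
Conditions: 7 (1.5 equiv), Pd(OAc)2 (cat), SPhos, K3PO4, toluene/H2O, 70 °C
Reagents that add atoms: none
Why: Suzuki–Miyaura coupling of an ortho-substituted aryl bromide with a 2-furylboronic acid should proceed with a dialkylbiarylphosphine-ligated palladium catalyst at moderate temperature, excess boronic acid offsetting protodeboronation, while the aryl silyl ether and the trisubstituted alkene stay inert.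

Step 4
Reactants: 9 3,3-dimethylpent-4-enoic acid
Product: 11 N-methoxy-N,3,3-trimethylpent-4-enamide, via acyl imidazole 10 (not isolated)
Conditions: CDI, CH2Cl2, rt; MeNH(OMe)·HCl, rt
Reagents that add atoms: N,O-dimethylhydroxylamine hydrochloride, CNOC.Cl
Why: Weinreb amide formation through the acyl imidazole is a standard acid activation–amidation that the remote quaternary carbon does not hinder.

Step 5
Reactants: 8 [3-(furan-2-yl)-5-methoxy-4-(3-methylbut-2-en-1-yl)phenoxy]triisopropylsilane; 11 N-methoxy-N,3,3-trimethylpent-4-enamide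
Product: 14 1-(5-Ar-furan-2-yl)-3,3-dimethylpent-4-en-1-one, via 5-lithiofuran 12 (not isolated), via lithium hemiaminal adduct 13 (not isolated)
Conditions: n-BuLi, THF, −78 → −20 °C; 11, −78 °C → rt; aq NH4Cl
Reagents that add atoms: none
Why: The furan C5–H is the most acidic proton of 8, so n-BuLi should metalate it selectively (heteroaryl α-lithiation), and acylation by the Weinreb amide stops at the ketone because the chelated tetrahedral adduct persists until work-up (Weinreb ketone synthesis).

Step 6
Reactants: 14 1-(5-Ar-furan-2-yl)-3,3-dimethylpent-4-en-1-one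
Product: 17 2-diazo-1-(5-Ar-furan-2-yl)-3,3-dimethylpent-4-en-1-one, via lithium enolate 15 (not isolated), via trifluoroacetyl diketone 16 (not isolated)
Conditions: LiHMDS, THF, −78 °C; CF3CO2CH2CF3, −78 °C; aq HCl wash; then MsN3, Et3N, H2O, MeCN, rt
Reagents that add atoms: methanesulfonyl azide, CS(=O)(=O)N=[N+]=[N-]
Why: Detrifluoroacetylative diazo transfer: the only enolisable CH2 is C-trifluoroacetylated, the acidic 1,3-diketone takes a diazo group from the sulfonyl azide under amine base, and loss of the trifluoroacetyl group as the N-acylsulfonamide leaves the α-diazo ketone.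

Step 7
Reactants: 18 tetrahydrofuran (reactant and solvent)
Product: 21 triisopropyl(vinyloxy)silane, via 2-lithiotetrahydrofuran 19 (not isolated), via lithium ethenolate 20 (not isolated)
Conditions: n-BuLi, THF, rt, 16 h; TIPSCl, DMPU, 0 °C → rt
Reagents that add atoms: chlorotriisopropylsilane, CC(C)[Si](Cl)(C(C)C)C(C)C
Why: α-Lithiated THF undergoes the known [3+2] cycloreversion to ethene and the lithium enolate of acetaldehyde, and O-silylation of that enolate gives the vinyl silyl ether (enolate silylation).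

Step 8
Reactants: 21 triisopropyl(vinyloxy)silane
Product: 23 (Z)-(2-bromoethenyloxy)triisopropylsilane, via dibromo ether 22 (not isolated)
Conditions: Br2, CH2Cl2, −78 °C; iPr2NEt, −78 °C → rt
Reagents that add atoms: bromine, BrBr
Why: Bromine adds across the electron-rich enol ether double bond at low temperature, the bulky silyl group keeping the Si–O bond intact, and amine-mediated loss of HBr from the α-bromo ether should give the 2-bromovinyl silyl ether, cis as with alkyl 2-bromovinyl ethers (bromination–dehydrobromination of an enol ether).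

Step 9
Reactants: 23 (Z)-(2-bromoethenyloxy)triisopropylsilane
Product: 25 (ethynyloxy)triisopropylsilane, via lithium silyloxyacetylide 24 (not isolated)
Conditions: LDA (2.2 equiv), THF, −78 °C; H2O, −78 °C
Reagents that add atoms: none
Why: Proposed new method: in the Z isomer the C1–H and the C2–Br are anti, so LDA should effect E2 loss of HBr to the silyl ynol ether, which the second equivalent deprotonates to the acetylide that water reprotonates cold; the closest known reaction type is the amide-base dehydrohalogenation of (Z)-2-halovinyl alkyl ethers to alkoxyacetylenes, and the triisopropylsilyl group is relied on to suppress attack at silicon and oxygen-to-carbon silyl transfer.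

Step 10
Reactants: 17 2-diazo-1-(5-Ar-furan-2-yl)-3,3-dimethylpent-4-en-1-one; 25 (ethynyloxy)triisopropylsilane
Product: 30 2-Ar-7-(2-methylbut-3-en-2-yl)-6-(triisopropylsilyloxy)-1-benzofuran-4-ol, via furyl ketene 26 (not isolated), via silyloxycyclobutenone 27 (not isolated), via dienylketene 28 (not isolated), via dienone tautomer 29 (not isolated)
Conditions: 25 (3 equiv), hν (300 nm), ClCH2CH2Cl (degassed), rt; then 80 °C
Reagents that add atoms: none
Why: Proposed new method: irradiation expels N2 with 1,2-shift of the furyl group from the carbonyl carbon to the diazo carbon (Wolff rearrangement) to give furyl(tert-alkyl)ketene 26; the nucleophilic CH terminus of ynol ether 25 attacks the ketene carbonyl carbon and the adduct closes to cyclobutenone 27 ([2+2], forming C4–C5 and C6–C7), which opens by reversible 4π electrocyclic cleavage to dienylketene 28. Ring A is then closed by 6π electrocyclisation of the ketene onto furan C3 (six-membered, forming C3a–C4), and dienone 29 tautomerises to the phenol. The closest known reaction type is the photochemical Danheiser benzannulation of aryl and heteroaryl α-diazo ketones with silyloxyalkynes; what is new is the tert-alkyl group on the diazo carbon, which makes the ketene disubstituted and hindered, and the unsubstituted ynol ether. No stereocentre is formed, 27 and 29 being racemic intermediates that converge on the aromatic product. The regiochemistry needed is secured by polarity, since the ketene carbonyl carbon joins the CH carbon of the ynol ether so that OSi arrives at C6 and H at C5, and the electrocyclisation can only reach furan C3 because the other neighbour of the migrating furan carbon is the ring oxygen. Preference for Wolff rearrangement over carbene 1,2-shift or addition to the vinyl group is expected from the high migratory aptitude of the 2-furyl group, and the phenol forms mainly in the dark heating stage when little ketene is left to acylate it.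

Step 11
Reactants: 30 2-Ar-7-(2-methylbut-3-en-2-yl)-6-(triisopropylsilyloxy)-1-benzofuran-4-ol
Product: 31 2-[5-hydroxy-3-methoxy-2-(3-methylbut-2-en-1-yl)phenyl]-7-(2-methylbut-3-en-2-yl)-1-benzofuran-4,6-diol
Conditions: TBAF, AcOH, THF, 0 °C, Ar
Reagents that add atoms: none
Why: Buffered fluoride should cleave both aryl triisopropylsilyl ethers and leave the two alkenes, the methyl ether and the benzofuran untouched (silyl ether deprotection).

**Compound list**

1 | 3-bromo-5-methoxyphenol | COc1cc(O)cc(Br)c1 | starting material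
2 | (3-bromo-5-methoxyphenoxy)triisopropylsilane | COc1cc(O[Si](C(C)C)(C(C)C)C(C)C)cc(Br)c1 | intermediate
3 | prenyl bromide (1-bromo-3-methylbut-2-ene) | CC(C)=CCBr | starting material
4 | [2-bromo-6-methoxy-4-(triisopropylsilyloxy)phenyl]lithium | COc1cc(O[Si](C(C)C)(C(C)C)C(C)C)cc(Br)c1[Li] | intermediate
5 | [2-bromo-6-methoxy-4-(triisopropylsilyloxy)phenyl]copper | COc1cc(O[Si](C(C)C)(C(C)C)C(C)C)cc(Br)c1[Cu] | intermediate
6 | [3-bromo-5-methoxy-4-(3-methylbut-2-en-1-yl)phenoxy]triisopropylsilane | COc1cc(O[Si](C(C)C)(C(C)C)C(C)C)cc(Br)c1CC=C(C)C | intermediate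
7 | furan-2-boronic acid | OB(O)c1ccco1 | starting material
8 | [3-(furan-2-yl)-5-methoxy-4-(3-methylbut-2-en-1-yl)phenoxy]triisopropylsilane (2-Ar-furan) | COc1cc(O[Si](C(C)C)(C(C)C)C(C)C)cc(-c2ccco2)c1CC=C(C)C | intermediate
9 | 3,3-dimethylpent-4-enoic acid | C=CC(C)(C)CC(=O)O | starting material
10 | 1-(imidazol-1-yl)-3,3-dimethylpent-4-en-1-one | C=CC(C)(C)CC(=O)n1ccnc1 | intermediate
11 | N-methoxy-N,3,3-trimethylpent-4-enamide | C=CC(C)(C)CC(=O)N(C)OC | intermediate
12 | (5-Ar-furan-2-yl)lithium | [Li]c1ccc(-c2cc(O[Si](C(C)C)(C(C)C)C(C)C)cc(OC)c2CC=C(C)C)o1 | intermediate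
13 | lithium 1-(5-Ar-furan-2-yl)-1-[methoxy(methyl)amino]-3,3-dimethylpent-4-en-1-olate (racemic) | C=CC(C)(C)CC([O-])(N(C)OC)c1ccc(-c2cc(O[Si](C(C)C)(C(C)C)C(C)C)cc(OC)c2CC=C(C)C)o1.[Li+] | intermediate
14 | 1-(5-Ar-furan-2-yl)-3,3-dimethylpent-4-en-1-one | C=CC(C)(C)CC(=O)c1ccc(-c2cc(O[Si](C(C)C)(C(C)C)C(C)C)cc(OC)c2CC=C(C)C)o1 | intermediate
15 | lithium enolate of 14 (enolate geometry not defined) | C=CC(C)(C)C=C([O-])c1ccc(-c2cc(O[Si](C(C)C)(C(C)C)C(C)C)cc(OC)c2CC=C(C)C)o1.[Li+] | intermediate
16 | 2-(2,2,2-trifluoroacetyl) derivative of 14 (racemic, largely enolised) | C=CC(C)(C)C(C(=O)C(F)(F)F)C(=O)c1ccc(-c2cc(O[Si](C(C)C)(C(C)C)C(C)C)cc(OC)c2CC=C(C)C)o1 | intermediate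
17 | 2-diazo-1-(5-Ar-furan-2-yl)-3,3-dimethylpent-4-en-1-one | C=CC(C)(C)C(=[N+]=[N-])C(=O)c1ccc(-c2cc(O[Si](C(C)C)(C(C)C)C(C)C)cc(OC)c2CC=C(C)C)o1 | intermediate
18 | tetrahydrofuran | C1CCOC1 | starting material
19 | 2-lithiotetrahydrofuran (racemic) | [Li]C1CCCO1 | intermediate
20 | lithium ethenolate | [Li+].[O-]C=C | intermediate
21 | triisopropyl(vinyloxy)silane | C=CO[Si](C(C)C)(C(C)C)C(C)C | intermediate
22 | (1,2-dibromoethoxy)triisopropylsilane (racemic) | BrCC(Br)O[Si](C(C)C)(C(C)C)C(C)C | intermediate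
23 | (Z)-(2-bromoethenyloxy)triisopropylsilane | Br/C=C\O[Si](C(C)C)(C(C)C)C(C)C | intermediate
24 | lithium (triisopropylsilyloxy)acetylide | [Li]C#CO[Si](C(C)C)(C(C)C)C(C)C | intermediate
25 | (ethynyloxy)triisopropylsilane, i.e. (triisopropylsilyloxy)ethyne | C#CO[Si](C(C)C)(C(C)C)C(C)C | intermediate
26 | 2-(5-Ar-furan-2-yl)-3,3-dimethylpenta-1,4-dien-1-one (ketene) | C=CC(C)(C)C(=C=O)c1ccc(-c2cc(O[Si](C(C)C)(C(C)C)C(C)C)cc(OC)c2CC=C(C)C)o1 | intermediate
27 | 4-(5-Ar-furan-2-yl)-4-(2-methylbut-3-en-2-yl)-3-(triisopropylsilyloxy)cyclobut-2-en-1-one (racemic) | C=CC(C)(C)C1(c2ccc(-c3cc(O[Si](C(C)C)(C(C)C)C(C)C)cc(OC)c3CC=C(C)C)o2)C(=O)C=C1O[Si](C(C)C)(C(C)C)C(C)C | intermediate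
28 | 4-(5-Ar-furan-2-yl)-5,5-dimethyl-3-(triisopropylsilyloxy)hepta-1,3,6-trien-1-one (dienylketene, furyl cis to the ketene arm) | O=C=C/C(O[Si](C(C)C)(C(C)C)C(C)C)=C(\c1ccc(-c2cc(O[Si](C(C)C)(C(C)C)C(C)C)cc(OC)c2CC=C(C)C)o1)C(C)(C)C=C | intermediate
29 | 2-Ar-7-(2-methylbut-3-en-2-yl)-6-(triisopropylsilyloxy)-3aH-1-benzofuran-4-one (racemic) | O=C1C=C(O[Si](C(C)C)(C(C)C)C(C)C)C(C(C)(C)C=C)=C2OC(-c3cc(O[Si](C(C)C)(C(C)C)C(C)C)cc(OC)c3CC=C(C)C)=CC12 | intermediate
30 | 2-Ar-7-(2-methylbut-3-en-2-yl)-6-(triisopropylsilyloxy)-1-benzofuran-4-ol | C=CC(C)(C)c1c(O[Si](C(C)C)(C(C)C)C(C)C)cc(O)c2cc(-c3cc(O[Si](C(C)C)(C(C)C)C(C)C)cc(OC)c3CC=C(C)C)oc12 | intermediate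
31 | 2-[5-hydroxy-3-methoxy-2-(3-methylbut-2-en-1-yl)phenyl]-7-(2-methylbut-3-en-2-yl)-1-benzofuran-4,6-diol | C=CC(C)(C)c1c(O)cc(O)c2cc(-c3cc(O)cc(OC)c3CC=C(C)C)oc12 | target

**Step count**

Total steps: 11. Longest linear sequence: 7 (steps 1, 2, 3, 5, 6, 10, 11).

**Steps most likely to fail**

Step 10 (labelled). What may go wrong: carbene-type 1,2-shift or addition to the vinyl group may outrun furyl migration in the hindered diazo ketone. The cycloaddition of the disubstituted ketene may also be slow enough that the ketene dimerises, acylates the product phenol or leaves the terminal ynol ether to polymerise.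
Fallback (known chemistry; sets out from 8 through its lithio derivative 12, and from 25; comes back at 30): the tert-alkyl group is left off the diazo carbon and C7 is reverse-prenylated after ring A exists. 12 would be acetylated with N-methoxy-N-methylacetamide through the lithium hemiaminal adduct F1 to the methyl ketone F2. Its lithium enolate F3 would be trifluoroacetylated to the diketone F4, and diazo transfer would give the diazomethyl ketone F5, the substrate class on which this benzannulation is established. Irradiation with 25 and heating should lead, through the ketene F6, the cyclobutenone F7, the dienylketene F8 and the dienone F9, to the 7-unsubstituted benzofuranol F10. Bromination with one equivalent of NBS at low temperature is expected at C7, para to the free C4 hydroxyl and the most nucleophilic position of 4,6-dioxygenated benzofurans, giving the 7-bromide F11. Coupling of F11 with 3,3-dimethylallylboronic acid pinacol ester, using Pd(OAc)2 and a bulky dialkylbiarylphosphine chosen for the branched (γ) product with K3PO4 in THF/H2O, would form the quaternary C7–C bond and give 30.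

Step 9 (labelled). What may go wrong: the base may deprotonate C2 with loss of silanolate, silicon may migrate from oxygen to carbon in the lithium acetylide, or the ynol ether may hydrolyse on quench.
Fallback (known chemistry; sets out from 17, comes back at 31): 25 is replaced by an alkyl ynol ether whose alkyl group is fluoride-labile, made by the established trichloroethylene route to terminal alkoxyacetylenes. 2-(Trimethylsilyl)ethanol, KH and trichloroethylene should give the (E)-1,2-dichlorovinyl ether F12. n-BuLi at −78 °C would convert it into the lithium alkoxyacetylide F13, and a methanol quench would give [2-(ethynyloxy)ethyl]trimethylsilane F14. Used in step 10 in place of 25, F14 should give, through ketene 26, the cyclobutenone F15, the dienylketene F16 and the dienone F17, the 6-[2-(trimethylsilyl)ethoxy]benzofuranol F18. TBAF in DMF with warming would then remove the 2-(trimethylsilyl)ethyl group and the ring-B silyl group together to give 31.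

Step 6. What may go wrong: C-acylation at the α-carbon next to the quaternary centre may be slow, and retro-Claisen loss of the trifluoroacetyl group may precede diazo transfer onto the congested diketone, returning 14.
Fallback (sets out from 14, comes back at 17): the activate-and-cleave sequence is replaced by direct diazo transfer to a preformed enolate. KHMDS in THF at −78 °C would give the potassium enolate F19, which is treated with 4-nitrobenzenesulfonyl azide; the electron-poor sulfonyl group favours collapse of the enolate–azide adduct to the diazo ketone 17 and the sulfonamide.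

**Further compounds**

F1 | step 10 | lithium 1-(5-Ar-furan-2-yl)-1-[methoxy(methyl)amino]ethan-1-olate (racemic) | CC([O-])(N(C)OC)c1ccc(-c2cc(O[Si](C(C)C)(C(C)C)C(C)C)cc(OC)c2CC=C(C)C)o1.[Li+]
F2 | step 10 | 1-(5-Ar-furan-2-yl)ethan-1-one | CC(=O)c1ccc(-c2cc(O[Si](C(C)C)(C(C)C)C(C)C)cc(OC)c2CC=C(C)C)o1
F3 | step 10 | lithium 1-(5-Ar-furan-2-yl)ethenolate | C=C([O-])c1ccc(-c2cc(O[Si](C(C)C)(C(C)C)C(C)C)cc(OC)c2CC=C(C)C)o1.[Li+]
F4 | step 10 | 4,4,4-trifluoro-1-(5-Ar-furan-2-yl)butane-1,3-dione | O=C(CC(=O)C(F)(F)F)c1ccc(-c2cc(O[Si](C(C)C)(C(C)C)C(C)C)cc(OC)c2CC=C(C)C)o1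
F5 | step 10 | 2-diazo-1-(5-Ar-furan-2-yl)ethan-1-one | [N-]=[N+]=CC(=O)c1ccc(-c2cc(O[Si](C(C)C)(C(C)C)C(C)C)cc(OC)c2CC=C(C)C)o1
F6 | step 10 | 2-(5-Ar-furan-2-yl)ethen-1-one (ketene) | O=C=Cc1ccc(-c2cc(O[Si](C(C)C)(C(C)C)C(C)C)cc(OC)c2CC=C(C)C)o1
F7 | step 10 | 4-(5-Ar-furan-2-yl)-3-(triisopropylsilyloxy)cyclobut-2-en-1-one (racemic) | O=C1C=C(O[Si](C(C)C)(C(C)C)C(C)C)C1c1ccc(-c2cc(O[Si](C(C)C)(C(C)C)C(C)C)cc(OC)c2CC=C(C)C)o1
F8 | step 10 | 4-(5-Ar-furan-2-yl)-3-(triisopropylsilyloxy)buta-1,3-dien-1-one (furyl cis to the ketene arm) | O=C=C/C(O[Si](C(C)C)(C(C)C)C(C)C)=C\c1ccc(-c2cc(O[Si](C(C)C)(C(C)C)C(C)C)cc(OC)c2CC=C(C)C)o1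
F9 | step 10 | 2-Ar-6-(triisopropylsilyloxy)-3aH-1-benzofuran-4-one (racemic) | O=C1C=C(O[Si](C(C)C)(C(C)C)C(C)C)C=C2OC(-c3cc(O[Si](C(C)C)(C(C)C)C(C)C)cc(OC)c3CC=C(C)C)=CC12
F10 | step 10 | 2-Ar-6-(triisopropylsilyloxy)-1-benzofuran-4-ol | Oc1cc(O[Si](C(C)C)(C(C)C)C(C)C)cc2oc(-c3cc(O[Si](C(C)C)(C(C)C)C(C)C)cc(OC)c3CC=C(C)C)cc12
F11 | step 10 | 2-Ar-7-bromo-6-(triisopropylsilyloxy)-1-benzofuran-4-ol | Oc1cc(O[Si](C(C)C)(C(C)C)C(C)C)c(Br)c2oc(-c3cc(O[Si](C(C)C)(C(C)C)C(C)C)cc(OC)c3CC=C(C)C)cc12
F12 | step 9 | {2-[(E)-1,2-dichloroethenyloxy]ethyl}trimethylsilane | Cl/C=C(/Cl)OCC[Si](C)(C)C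
F13 | step 9 | lithium [2-(trimethylsilyl)ethoxy]acetylide | [Li]C#COCC[Si](C)(C)C
F14 | step 9 | [2-(ethynyloxy)ethyl]trimethylsilane | C#COCC[Si](C)(C)C
F15 | step 9 | 4-(5-Ar-furan-2-yl)-4-(2-methylbut-3-en-2-yl)-3-[2-(trimethylsilyl)ethoxy]cyclobut-2-en-1-one (racemic) | C=CC(C)(C)C1(c2ccc(-c3cc(O[Si](C(C)C)(C(C)C)C(C)C)cc(OC)c3CC=C(C)C)o2)C(=O)C=C1OCC[Si](C)(C)C
F16 | step 9 | 4-(5-Ar-furan-2-yl)-5,5-dimethyl-3-[2-(trimethylsilyl)ethoxy]hepta-1,3,6-trien-1-one (furyl cis to the ketene arm) | O=C=C/C(OCC[Si](C)(C)C)=C(\c1ccc(-c2cc(O[Si](C(C)C)(C(C)C)C(C)C)cc(OC)c2CC=C(C)C)o1)C(C)(C)C=C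
F17 | step 9 | 2-Ar-7-(2-methylbut-3-en-2-yl)-6-[2-(trimethylsilyl)ethoxy]-3aH-1-benzofuran-4-one (racemic) | O=C1C=C(OCC[Si](C)(C)C)C(C(C)(C)C=C)=C2OC(-c3cc(O[Si](C(C)C)(C(C)C)C(C)C)cc(OC)c3CC=C(C)C)=CC12
F18 | step 9 | 2-Ar-7-(2-methylbut-3-en-2-yl)-6-[2-(trimethylsilyl)ethoxy]-1-benzofuran-4-ol | C=CC(C)(C)c1c(OCC[Si](C)(C)C)cc(O)c2cc(-c3cc(O[Si](C(C)C)(C(C)C)C(C)C)cc(OC)c3CC=C(C)C)oc12
F19 | step 6 | potassium enolate of 14 (enolate geometry not defined) | C=CC(C)(C)C=C([O-])c1ccc(-c2cc(O[Si](C(C)C)(C(C)C)C(C)C)cc(OC)c2CC=C(C)C)o1.[K+]
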